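## Retrosynthetic overview

1. Carbon supply: the C15 chain is bought as (2E,6E)-farnesol 1 and the bicyclic core as 5,7-dihydroxycoumarin 2. No C–C bond and no ring is made (ring A, the arene, and ring B, the pyranone, arrive intact), so every strategic bond is C–O.
2. Last disconnection: C9–O and C10–O of the syn-diol lead back to a 9E-alkene next to the C11 tertiary alcohol. One hydroxyl-docked enantioselective osmylation sets both stereocentres.
3. Middle disconnection (union of the halves): the aryl O7–C1 ether leads back to a Mitsunobu reaction of a primary allylic alcohol with the 7-OH of the coumarin.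
4. First disconnection: C11–O, with the terminal alkene shifted from C10=C11 to C9=C10, leads back to hydroxyselenation and selenoxide elimination on farnesol.

Assumption: the (S,S)-diamine of step 3 (a known ligand, one reductive amination from commercial (S,S)-2,2'-bipyrrolidine, recovered after use, not counted as a route step) is taken to attack the 9Si,10Re face; if the first run shows the opposite sense, the (R,R)-antipode is used and nothing else changes.

## Route

Step 1
Reactants: 1 (2E,6E)-farnesol
Product: 5 (2E,6E,9E)-3,7,11-trimethyldodeca-2,6,9-triene-1,11-diol, via hydroxy selenide 3 (not isolated), via selenoxide 4 (not isolated)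
Conditions: PhSeCl (0.95 equiv), MeCN–H2O 5:1, 0 °C; then NaHCO3, NaIO4 (2.5 equiv), 0 °C to rt; chromatography
Reagents that add atoms: water, O; transient only (atoms in 3 and 4, lost again): PhSeCl, Cl[Se]c1ccccc1; NaIO4, [Na+].[O-]I(=O)(=O)=O
Why: Markovnikov hydroxyselenation followed by selenoxide syn-elimination: PhSe+ picks the least hindered, most electron-rich terminal isopropylidene in the aqueous medium (C2=C3 is deactivated by its allylic OH, C6=C7 is more shielded), water opens the seleniranium ion at tertiary C11, and the selenoxide has only the C9 hydrogens to take, which gives the 9E-alkene and erases the racemic C10 centre of 3 and 4.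

Step 2
Reactants: 5 (2E,6E,9E)-3,7,11-trimethyldodeca-2,6,9-triene-1,11-diol; 2 5,7-dihydroxycoumarin (1.5 equiv)
Product: 6 coumarin ether 5-hydroxy-7-{[(2E,6E,9E)-11-hydroxy-3,7,11-trimethyldodeca-2,6,9-trien-1-yl]oxy}-2H-chromen-2-one
Conditions: PPh3 (1.2 equiv), DIAD (1.2 equiv), THF, 0 °C to rt
Reagents that add atoms: none
Why: Mitsunobu etherification: PPh3/DIAD activates only the primary allylic alcohol (the tertiary C11–OH is inert), the more acidic and unhindered 7-OH (para-vinylogous to the lactone carbonyl, whereas 5-OH is peri to H-4) attacks C1 by SN2, excess 2 holds back the bis-ether, and no stereocentre or alkene geometry is touched.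

Step 3
Reactants: 6 coumarin ether
Product: 9 target 5-hydroxy-7-{[(2E,6E,9S,10R)-9,10,11-trihydroxy-3,7,11-trimethyldodeca-2,6-dien-1-yl]oxy}-2H-chromen-2-one, via aryl silyl ether 7 (not isolated), via osmate ester 8 (not isolated)
Conditions: HMDS (0.6 equiv), CH2Cl2, reflux, evaporate; OsO4 (1.0 equiv), (2S,2'S)-1,1'-bis(3,3-dimethylbutyl)-2,2'-bipyrrolidine (1.1 equiv), CH2Cl2, −78 °C; aq Na2SO3, THF, 50 °C, work-up at pH 5
Reagents that add atoms: osmium tetroxide, O=[Os](=O)(=O)=O; transient only (atoms in 7 and 8, lost again): HMDS, C[Si](C)(C)N[Si](C)(C)C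
Why: Proposed new method: hydroxyl-docked enantioselective dihydroxylation with a stoichiometric OsO4·chiral tertiary diamine reagent, in which chelation by the bipyrrolidine (a chiral counterpart of TMEDA) makes the oxo ligands of octavalent osmium strong hydrogen-bond acceptors, so the only OH left after transient silylation of the phenol (C11–OH) docks the reagent on the adjacent C9=C10 bond, whose E-1,2-disubstitution also fits the crowded C2-symmetric pocket better than the two trisubstituted alkenes, the suprafacial [3+2] addition fixes the syn 9,10 relationship, and the ligand selects the 9Si,10Re face to give 9S,10R; the closest known reaction types are the achiral OsO4·TMEDA hydrogen-bond-directed dihydroxylation of allylic alcohols and the undirected stoichiometric chiral-diamine osmylation of E-alkenes, which have not been merged or used to pick one alkene of a polyene.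

## Compound list

1 | (2E,6E)-farnesol | C/C(=C\CO)CC/C=C(\C)CCC=C(C)C | starting material
2 | 5,7-dihydroxycoumarin | Oc1cc(O)c2ccc(=O)oc2c1 | starting material
3 | rac-(2E,6E)-3,7,11-trimethyl-10-(phenylselanyl)dodeca-2,6-diene-1,11-diol (hydroxy selenide, C10 racemic) | C/C(=C\CO)CC/C=C(\C)CCC([Se]c1ccccc1)C(C)(C)O | intermediate
4 | rac-(2E,6E)-3,7,11-trimethyl-10-(phenylseleninyl)dodeca-2,6-diene-1,11-diol (selenoxide, C10 racemic, both Se epimers) | C/C(=C\CO)CC/C=C(\C)CCC([Se](=O)c1ccccc1)C(C)(C)O | intermediate
5 | (2E,6E,9E)-3,7,11-trimethyldodeca-2,6,9-triene-1,11-diol | C/C(=C\CO)CC/C=C(\C)C/C=C/C(C)(C)O | intermediate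
6 | 5-hydroxy-7-{[(2E,6E,9E)-11-hydroxy-3,7,11-trimethyldodeca-2,6,9-trien-1-yl]oxy}-2H-chromen-2-one | C/C(=C\COc1cc(O)c2ccc(=O)oc2c1)CC/C=C(\C)C/C=C/C(C)(C)O | intermediate
7 | 5-O-trimethylsilyl ether of 6 | C/C(=C\COc1cc(O[Si](C)(C)C)c2ccc(=O)oc2c1)CC/C=C(\C)C/C=C/C(C)(C)O | intermediate
8 | (9S,10R)-9,10-diolate of 7 bound to a dioxo centre of hexavalent osmium chelated by the (S,S)-diamine (osmate ester) | C/C(=C\COc1cc(O[Si](C)(C)C)c2ccc(=O)oc2c1)CC/C=C(\C)C[C@@H]1O[Os-2]2(=O)(=O)(O[C@H]1C(C)(C)O)[N+]1(CCC(C)(C)C)CCC[C@H]1[C@@H]1CCC[N+]21CCC(C)(C)C | intermediate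
9 | 5-hydroxy-7-{[(2E,6E,9S,10R)-9,10,11-trihydroxy-3,7,11-trimethyldodeca-2,6-dien-1-yl]oxy}-2H-chromen-2-one (CNP0174708.1) | C/C(=C\COc1cc(O)c2ccc(=O)oc2c1)CC/C=C(\C)C[C@H](O)[C@@H](O)C(C)(C)O | target

## Summary

Total step count: 3. Longest linear sequence: 3 (1 → 5 → 6 → 9).

## Steps most likely to fail

**Step 3 (the proposed new step).**
- Risk: the docking hydrogen bond and the chiral pocket may disagree, which would lower the ee, or the electron-rich C6=C7 bond may compete.
- Fallback with known chemistry, from 7 back to 9. The achiral reagent OsO4·TMEDA (1.0 equiv, CH2Cl2, −78 °C) has an established hydrogen-bond-directed dihydroxylation of allylic alcohols. It gives the racemic TMEDA-chelated osmate ester F1.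
- Aq Na2SO3 in THF then frees the racemic syn-triol, that is 9 together with its (9R,10S)-enantiomer F2.
- Preparative HPLC on an amylose tris(3,5-dimethylphenylcarbamate) phase delivers 9 as the single enantiomer, at most half of the material.

**Step 1.**
- Risk: PhSe+ may discriminate only modestly between C10=C11 and C6=C7, and the diol derived from C6=C7 is hard to remove.
- Fallback, from 1 back to 3. NBS (1.05 equiv) in THF–H2O at 0 °C, where the coiled chain exposes mainly its terminus, gives the terminal bromohydrin rac-(2E,6E)-10-bromo-3,7,11-trimethyldodeca-2,6-diene-1,11-diol F3.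
- K2CO3 in MeOH closes it to rac-10,11-epoxyfarnesol F4.
- PhSeSePh/NaBH4 in EtOH opens the epoxide at secondary C10 to hydroxy selenide 3, which is oxidised with NaIO4 as in step 1.

**Step 2.**
- Risk: the 5-O-ether and the 5,7-bis-ether may form in amounts that spoil the yield.
- Fallback, from 5 back to 6. Ring B is built after the ether bond. The Mitsunobu reaction of 5 is run with bought 2,4,6-trihydroxybenzaldehyde F5. Its two ortho-OH groups are held back by chelation to the aldehyde, so only the 4-OH reacts, giving 2,6-dihydroxy-4-alkoxybenzaldehyde F6.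
- Ph3P=C=C=O (1.0 equiv, toluene, 90 °C) acylates one of the two equivalent ortho-phenols to the acyl ylide F7.
- F7 closes ring B by intramolecular Wittig olefination to 6. The remaining OH is by construction the 5-OH, so the regiochemistry cannot go astray.

## Further compounds

F1 | step 3 | racemic TMEDA-chelated osmate ester of 7 (hexavalent osmium, syn-9,10, one enantiomer drawn) | C/C(=C\COc1cc(O[Si](C)(C)C)c2ccc(=O)oc2c1)CC/C=C(\C)C[C@@H]1O[Os-2]2(=O)(=O)(O[C@H]1C(C)(C)O)[N+](C)(C)CC[N+]2(C)C
F2 | step 3 | (9R,10S)-enantiomer of 9 | C/C(=C\COc1cc(O)c2ccc(=O)oc2c1)CC/C=C(\C)C[C@@H](O)[C@H](O)C(C)(C)O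
F3 | step 1 | rac-(2E,6E)-10-bromo-3,7,11-trimethyldodeca-2,6-diene-1,11-diol | C/C(=C\CO)CC/C=C(\C)CCC(Br)C(C)(C)O
F4 | step 1 | rac-(2E,6E)-10,11-epoxyfarnesol | C/C(=C\CO)CC/C=C(\C)CCC1OC1(C)C
F5 | step 2 | 2,4,6-trihydroxybenzaldehyde (bought) | O=Cc1c(O)cc(O)cc1O
F6 | step 2 | 2,6-dihydroxy-4-{[(2E,6E,9E)-11-hydroxy-3,7,11-trimethyldodeca-2,6,9-trien-1-yl]oxy}benzaldehyde | C/C(=C\COc1cc(O)c(C=O)c(O)c1)CC/C=C(\C)C/C=C/C(C)(C)O
F7 | step 2 | mono-O-[(triphenylphosphoranylidene)acetyl] derivative of F6 (acyl ylide, not isolated) | C/C(=C\COc1cc(O)c(C=O)c(OC(=O)C=P(c2ccccc2)(c2ccccc2)c2ccccc2)c1)CC/C=C(\C)C/C=C/C(C)(C)O
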